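## Retrosynthetic overview

1. Ring E is closed last: the N–CH2 bond is made by intramolecular aza-Michael addition of the lactam N–H to an isopropenyl ketone released from β-chloro ketone 17. The acetate is set in the same pot.
2. Key C–C bond: the quaternary C(CH2OH)–CH2 bond comes from Ti(III) opening of spiro-epoxide 13. The epoxide carbon, normally an electrophile, reacts as a nucleophilic tertiary radical with the β-carbon of vinyl ketone 16.
3. The ring-B hydroxy-enone comes from a phenol by oxidative dearomatisation with water, then selective hydrogenation. Ring A comes from Pd-catalysed intramolecular ester α-arylation.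
4. Ring D (bridged lactam) comes from intramolecular amidoalkylation of a β-keto amide with formaldehyde. The benzylic quaternary centre comes from an asymmetric Michael addition to methyl acrylate.
5. Order of ring formation: B and C (from the tetralone) → D → A → B dearomatised → E.

Assumption: racemic 3-chloro-2-methylpropanoyl chloride is taken as commercial; rings are lettered A (cyclopentane), B (enone ring), C (carbocycle with both quaternary carbons), D (δ-lactam), E (nine-membered ring).

## Route

Step 1
Reactants: 1 5-methoxy-2-tetralone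
Product: 3 5-methoxy-2-oxo-1,2,3,4-tetrahydronaphthalene-1-carboxamide, via N-chlorosulfonyl amide 2 (not isolated)
Conditions: ClSO2NCO, CH2Cl2, 0 °C; then H2O/acetone, rt
Reagents that add atoms: chlorosulfonyl isocyanate, O=C=NS(=O)(=O)Cl
Why: The β-tetralone enol is C-carbamoylated at the benzylic C1 by chlorosulfonyl isocyanate and the N–SO2Cl group is hydrolysed on work-up (CSI amidation of a ketone); no stereocentre is fixed because 3 is enolised.

Step 2
Reactants: 3 5-methoxy-2-oxo-1,2,3,4-tetrahydronaphthalene-1-carboxamide; 4 methyl acrylate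
Product: 5 methyl 3-[(1R)-1-carbamoyl-5-methoxy-2-oxo-1,2,3,4-tetrahydronaphthalen-1-yl]propanoate
Conditions: N-(9-anthracenylmethyl)-O-allylcinchoninium or -cinchonidinium bromide (10 mol %, the pseudo-enantiomer that delivers (1R)-5), Cs2CO3 (0.5 equiv), toluene, −40 °C
Reagents that add atoms: none
Why: Phase-transfer-catalysed asymmetric Michael addition: the chiral ammonium–enolate ion pair blocks one enolate face and sets the benzylic quaternary centre as (R).

Step 3
Reactants: 5 methyl 3-[(1R)-1-carbamoyl-5-methoxy-2-oxo-1,2,3,4-tetrahydronaphthalen-1-yl]propanoate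
Product: 6 methyl 3-[(1R)-8-bromo-1-carbamoyl-5-methoxy-2-oxo-1,2,3,4-tetrahydronaphthalen-1-yl]propanoate
Conditions: NBS, MeCN, 0 °C
Reagents that add atoms: N-bromosuccinimide, BrN1C(=O)CCC1=O
Why: Electrophilic aromatic bromination para to the methoxy group (C8); this blocks that carbon against the acyliminium ion of step 4 and gives the handle for ring A.

Step 4
Reactants: 6 methyl 3-[(1R)-8-bromo-1-carbamoyl-5-methoxy-2-oxo-1,2,3,4-tetrahydronaphthalen-1-yl]propanoate
Product: 8 methyl 3-[(1R,5R)-10-bromo-7-methoxy-2,11-dioxo-3,4,5,6-tetrahydro-1,5-methano-3-benzazocin-1(2H)-yl]propanoate, via N-hydroxymethyl amide 7 (not isolated)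
Conditions: (CH2O)n, TFA, ClCH2CH2Cl, 60 °C
Reagents that add atoms: paraformaldehyde (formaldehyde), C=O
Why: Intramolecular amidoalkylation (Tscherniac–Einhorn/Mannich type): the N-acyliminium ion is attacked by the ketone enol at C3, the only enolisable α-carbon, and the one-carbon bridge can only span the ring cis-1,3, so the new bridgehead centre is dictated by the quaternary centre.

Step 5
Reactants: 8 methyl 3-[(1R,5R)-10-bromo-7-methoxy-2,11-dioxo-3,4,5,6-tetrahydro-1,5-methano-3-benzazocin-1(2H)-yl]propanoate
Product: 9 ring-A-closed tetracyclic anisole (ester α-carbon bonded to former C10; CO2Me on the face of the C11 ketone bridge)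
Conditions: Pd(OAc)2 (5 mol %), P(t-Bu)3·HBF4, LiHMDS (3 equiv), THF, 50 °C; then NaOMe (cat.), MeOH, rt
Reagents that add atoms: none
Why: Intramolecular Pd-catalysed α-arylation of the ester enolate (Buchwald–Hartwig type, 5-exo) closes ring A; the benzylic ester centre is epimerisable and methoxide equilibration leaves CO2Me on the face away from the lactam carbonyl, which lies under ring A.

Step 6
Reactants: 9 ring-A-closed tetracyclic anisole
Product: 10 tetracyclic phenol (OMe of 9 replaced by OH)
Conditions: BBr3, CH2Cl2, −78 → 0 °C
Reagents that add atoms: none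
Why: Lewis-acid O-demethylation of the aryl methyl ether; the methyl ester, lactam and ketone survive at low temperature and no stereocentre is touched.

Step 7
Reactants: 10 tetracyclic phenol
Product: 11 para-quinol dienone (tertiary OH on the ring A/B junction carbon, trans to CO2Me)
Conditions: PhI(OAc)2, MeCN/H2O (3:1), 0 °C
Reagents that add atoms: water, O
Why: Hypervalent-iodine oxidative dearomatisation of the para-substituted phenol to a para-quinol: water adds to the para carbon on the face anti to the adjacent ester (the lactam-carbonyl face), giving the tertiary alcohol trans to CO2Me.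

Step 8
Reactants: 11 para-quinol dienone
Product: 12 hydroxy-enone (disubstituted C=C of 11 saturated)
Conditions: H2 (1 atm), RhCl(PPh3)3 (10 mol %), benzene/EtOH, rt
Reagents that add atoms: none
Why: Wilkinson hydrogenation reduces only the disubstituted alkene of the cross-conjugated dienone; the tetrasubstituted enone alkene is inert and no stereocentre is formed.

Step 9
Reactants: 12 hydroxy-enone
Product: 13 spiro-epoxide at the former bridging ketone carbon (both epoxide epimers)
Conditions: ClCH2I, MeLi·LiBr (4 equiv each), THF, −78 °C → rt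
Reagents that add atoms: chloroiodomethane, ClCI
Why: Chloromethyllithium adds to the strained, unconjugated bridging ketone in preference to the hindered enone and the ester, and the chlorohydrin alkoxide closes to the epoxide (carbenoid epoxidation); the epoxide configuration is irrelevant because this carbon becomes a planar radical in step 11.

Step 10
Reactants: 14 3-chloro-2-methylpropanoyl chloride; 15 trimethyl(vinyl)silane
Product: 16 1-chloro-2-methylpent-4-en-3-one (racemic)
Conditions: AlCl3, CH2Cl2, −78 → −20 °C
Reagents that add atoms: none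
Why: Lewis-acid ipso-acylation of the vinylsilane (Friedel–Crafts type) with loss of Me3SiCl gives the vinyl ketone; its α-methyl centre is racemic and is re-set in step 12.

Step 11
Reactants: 13 spiro-epoxide; 16 1-chloro-2-methylpent-4-en-3-one
Product: 17 quaternary hydroxymethyl chloro-ketone (CH2OH and CH2CH2C(=O)CH(CH3)CH2Cl on the former epoxide carbon; chain syn to the lactam bridge)
Conditions: Cp2TiCl2 (0.3 equiv), Mn, 2,4,6-collidine·HCl (2.5 equiv), 16 (3 equiv), THF, rt
Reagents that add atoms: none
Why: Nugent–RajanBabu reductive epoxide opening: Cp2TiCl cleaves the tertiary C–O bond to a β-titanoxy tertiary radical, which adds to the vinyl ketone (Giese addition) and forges the quaternary centre with its CH2OH arm; the planar radical is attacked on the face syn to the lactam bridge because the ring-A ester screens the other face.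

Step 12
Reactants: 17 quaternary hydroxymethyl chloro-ketone
Product: 20 CNP0211170.1 (target), via primary acetate 18 (not isolated), via isopropenyl ketone 19 (not isolated)
Conditions: Ac2O, Et3N, DMAP (cat.), CH2Cl2, 0 °C; then Cs2CO3, MeCN, 50 °C, 2 mM
Reagents that add atoms: acetic anhydride, CC(=O)OC(C)=O
Why: Selective acetylation of the primary alcohol, then E1cB loss of HCl and intramolecular aza-Michael addition of the lactam N–H closes the nine-membered ring, which is possible only with the chain on the lactam face; the α-methyl centre equilibrates through the enolate to the more stable epimer, expected to be the natural one.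

## Compound list

1 | 5-methoxy-2-tetralone | O=C1CCc2c(OC)cccc2C1 | starting material
2 | N-(chlorosulfonyl)-5-methoxy-2-oxo-1,2,3,4-tetrahydronaphthalene-1-carboxamide | O=C(NS(=O)(=O)Cl)C1C(=O)CCc2c(OC)cccc21 | intermediate
3 | 5-methoxy-2-oxo-1,2,3,4-tetrahydronaphthalene-1-carboxamide | NC(=O)C1C(=O)CCc2c(OC)cccc21 | intermediate
4 | methyl acrylate | C=CC(=O)OC | starting material
5 | methyl 3-[(1R)-1-carbamoyl-5-methoxy-2-oxo-1,2,3,4-tetrahydronaphthalen-1-yl]propanoate | COC(=O)CC[C@]1(C(N)=O)C(=O)CCc2c(OC)cccc21 | intermediate
6 | methyl 3-[(1R)-8-bromo-1-carbamoyl-5-methoxy-2-oxo-1,2,3,4-tetrahydronaphthalen-1-yl]propanoate | COC(=O)CC[C@]1(C(N)=O)C(=O)CCc2c(OC)ccc(Br)c21 | intermediate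
7 | N-(hydroxymethyl) amide of 6 | COC(=O)CC[C@]1(C(=O)NCO)C(=O)CCc2c(OC)ccc(Br)c21 | intermediate
8 | methyl 3-[(1R,5R)-10-bromo-7-methoxy-2,11-dioxo-3,4,5,6-tetrahydro-1,5-methano-3-benzazocin-1(2H)-yl]propanoate | COC(=O)CC[C@@]12C(=O)NC[C@@H](Cc3c(OC)ccc(Br)c31)C2=O | intermediate
9 | ring-A-closed tetracyclic anisole: 8 with the ester α-carbon bonded to C10 in place of Br (indane-type ring A), CO2Me on the face of the C11 ketone bridge | COC(=O)[C@@H]1C[C@@]23C(=O)NC[C@@H](Cc4c(OC)ccc1c42)C3=O | intermediate
10 | tetracyclic phenol: 9 with OH in place of OMe | COC(=O)[C@@H]1C[C@@]23C(=O)NC[C@@H](Cc4c(O)ccc1c42)C3=O | intermediate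
11 | para-quinol dienone: tertiary OH on the ring A/B junction carbon (trans to CO2Me), cross-conjugated dienone in ring B | COC(=O)[C@@H]1C[C@@]23C(=O)NC[C@@H](CC5=C2[C@]1(O)C=CC5=O)C3=O | intermediate
12 | hydroxy-enone: 11 with the disubstituted ring-B alkene saturated | COC(=O)[C@@H]1C[C@@]23C(=O)NC[C@@H](CC5=C2[C@]1(O)CCC5=O)C3=O | intermediate
13 | spiro-epoxide of 12 at the bridging ketone carbon (mixture of epoxide epimers) | COC(=O)[C@@H]1C[C@@]23C(=O)NC[C@@H](CC5=C2[C@]1(O)CCC5=O)C34CO4 | intermediate
14 | 3-chloro-2-methylpropanoyl chloride (racemic) | CC(CCl)C(=O)Cl | starting material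
15 | trimethyl(vinyl)silane | C=C[Si](C)(C)C | starting material
16 | 1-chloro-2-methylpent-4-en-3-one (racemic) | C=CC(=O)C(C)CCl | intermediate
17 | quaternary hydroxymethyl chloro-ketone: CH2OH and CH2CH2C(=O)CH(CH3)CH2Cl on the former epoxide carbon, chain syn to the lactam bridge (epimers at CH(CH3)) | COC(=O)[C@@H]1C[C@@]23C(=O)NC[C@@H](CC5=C2[C@]1(O)CCC5=O)[C@]3(CO)CCC(=O)C(C)CCl | intermediate
18 | primary acetate of 17 | COC(=O)[C@@H]1C[C@@]23C(=O)NC[C@@H](CC5=C2[C@]1(O)CCC5=O)[C@]3(COC(C)=O)CCC(=O)C(C)CCl | intermediate
19 | isopropenyl ketone from 18 (HCl eliminated) | COC(=O)[C@@H]1C[C@@]23C(=O)NC[C@@H](CC5=C2[C@]1(O)CCC5=O)[C@]3(COC(C)=O)CCC(=O)C(C)=C | intermediate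
20 | CNP0211170.1, pentacyclic acetoxymethyl keto-lactam methyl ester | COC(=O)[C@@H]1C[C@@]23C(=O)N4C[C@@H](CC5=C2[C@]1(O)CCC5=O)[C@]3(COC(C)=O)CCC(=O)[C@H](C)C4 | target

## Step count and risks

Total step count: 12. Longest linear sequence: 11 (steps 1–9, 11, 12; step 10 is a one-step side branch).

The three steps most likely to fail:

**Step 11.** The intermolecular radical addition must form a hindered quaternary centre, and its facial selectivity rests on screening by the ring-A ester. Fallback, a polar route with no radical, setting out from 13 and returning at 17: BF3·OEt2 rearranges the epoxide (Meinwald) to the α-branched aldehyde F1. Pyrrolidine/AcOH-catalysed Michael addition of its enamine to 16 then gives the quaternary keto-aldehyde F2, and NaBH(OAc)3 reduces only the aldehyde to give 17.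

**Step 12.** Closing a nine-membered ring by aza-Michael addition of a weakly nucleophilic lactam N–H may be slow or may give the wrong methyl epimer. Fallback, making the N–C bond first and closing ring E by the C–C bond, setting out from 13 and returning at 20: Cs2CO3-catalysed aza-Michael addition of the lactam N–H to methacrolein gives the N-(2-methyl-3-oxopropyl) lactam F3. Nozaki–Hiyama–Kishi addition of vinyl bromide (CrCl2, cat. NiCl2) gives the allylic alcohol F4, and Dess–Martin oxidation gives the N-tethered vinyl ketone F5. Cp2TiCl-mediated epoxide opening then closes ring E by intramolecular radical conjugate addition, which the tether allows only on the lactam face, giving the primary alcohol F6. Ac2O/pyridine acetylates it to 20.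

**Step 7.** The iodine(III) dearomatisation may give a low yield or the wrong face at the carbinol carbon. Fallback, a singlet-oxygen route through a hydroperoxide, setting out from 10 and returning at 11: Oxone/NaHCO3 in MeCN/H2O converts the phenolate to the para-peroxyquinol F7, and Me2S reduces the hydroperoxide to 11.

Further compounds
F1 | step 11 | α-branched aldehyde from Meinwald rearrangement of 13 (CHO and H on the former epoxide carbon) | COC(=O)[C@@H]1C[C@@]23C(=O)NC[C@@H](CC5=C2[C@]1(O)CCC5=O)C3C=O
F2 | step 11 | quaternary keto-aldehyde (CHO in place of CH2OH of 17) | COC(=O)[C@@H]1C[C@@]23C(=O)NC[C@@H](CC5=C2[C@]1(O)CCC5=O)[C@]3(C=O)CCC(=O)C(C)CCl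
F3 | step 12 | N-(2-methyl-3-oxopropyl) lactam of epoxide 13 | COC(=O)[C@@H]1C[C@@]23C(=O)N(CC(C)C=O)C[C@@H](CC5=C2[C@]1(O)CCC5=O)C34CO4
F4 | step 12 | N-(3-hydroxy-2-methylpent-4-enyl) lactam (allylic alcohol) | COC(=O)[C@@H]1C[C@@]23C(=O)N(CC(C)C(O)C=C)C[C@@H](CC5=C2[C@]1(O)CCC5=O)C34CO4
F5 | step 12 | N-(2-methyl-3-oxopent-4-enyl) lactam (N-tethered vinyl ketone) | COC(=O)[C@@H]1C[C@@]23C(=O)N(CC(C)C(=O)C=C)C[C@@H](CC5=C2[C@]1(O)CCC5=O)C34CO4
F6 | step 12 | deacetyl target (primary alcohol, ring E closed) | COC(=O)[C@@H]1C[C@@]23C(=O)N4C[C@@H](CC5=C2[C@]1(O)CCC5=O)[C@]3(CO)CCC(=O)[C@H](C)C4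
F7 | step 7 | para-peroxyquinol (OOH in place of OH of 11) | COC(=O)[C@@H]1C[C@@]23C(=O)NC[C@@H](CC5=C2[C@]1(OO)C=CC5=O)C3=O
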